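**Retrosynthetic overview**

1. The last ring bond is the ether C–O bond at the fully substituted α-carbon of the lactone; cutting it opens the 6,8-dioxabicyclo[3.2.2]nonan-7-one to a seven-membered β-keto lactone with a free secondary alcohol. Ketone reduction and desilylation follow the ring closure.
2. The seven-membered keto lactone (ring A, formed first) comes from a dioxinone: thermal acylketene formation and capture by the tertiary alcohol (second C–O disconnection).
3. The anti-diol comes from epoxidation and hydrolysis of an E-trisubstituted alkene; the chain is joined by γ-alkylation of a dioxinone dienolate with a nerol-derived allylic bromide.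
4. The 5-substituted dioxinone comes from a B-alkyl Suzuki coupling of an iodo-dioxinone with a Z-diene built from propargyl alcohol.
5. Ring order: seven-membered lactone (ring A), then the six-membered 1,4-dioxan-2-one (ring B) by oxidative etherification, which completes the bicycle.

Assumption: reagents and catalysts (including the L-fructose-derived Shi ketone and the CBS oxazaborolidine) are bought; the carbon skeleton comes from nerol, propargyl alcohol, vinylboronic acid pinacol ester and 2,2,6-trimethyl-4H-1,3-dioxin-4-one. TBDPS = tert-butyldiphenylsilyl, TES = triethylsilyl.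

**Route**

Step 1
Reactants: 1 nerol [(2Z)-3,7-dimethylocta-2,6-dien-1-ol]
Product: 2 tert-butyl{[(2Z)-3,7-dimethylocta-2,6-dien-1-yl]oxy}diphenylsilane
Conditions: TBDPSCl, imidazole, DMF, 0 °C to rt
Reagents that add atoms: tert-butyl(chloro)diphenylsilane, CC(C)(C)[Si](Cl)(c1ccccc1)c1ccccc1
Why: Silyl ether protection of the primary allylic alcohol; the bulky group later shields and deactivates the neighbouring Z-alkene and survives acid, base and heat.

Step 2
Reactants: 2 tert-butyl{[(2Z)-3,7-dimethylocta-2,6-dien-1-yl]oxy}diphenylsilane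
Product: 3 (2E,6Z)-8-[(tert-butyldiphenylsilyl)oxy]-2,6-dimethylocta-2,6-dien-1-ol
Conditions: SeO2 (20 mol %), tBuOOH, salicylic acid (10 mol %), CH2Cl2, rt
Reagents that add atoms: tert-butyl hydroperoxide, CC(C)(C)OO
Why: Riley allylic oxidation (ene reaction then [2,3]-sigmatropic shift) hydroxylates the (E)-methyl group of the electron-rich distal alkene and gives the E-allylic alcohol, the alkene next to the silyloxy group being deactivated.

Step 3
Reactants: 3 (2E,6Z)-8-[(tert-butyldiphenylsilyl)oxy]-2,6-dimethylocta-2,6-dien-1-ol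
Product: 4 {[(2Z,6E)-8-bromo-3,7-dimethylocta-2,6-dien-1-yl]oxy}(tert-butyl)diphenylsilane
Conditions: CBr4, PPh3, CH2Cl2, −20 to 0 °C
Reagents that add atoms: carbon tetrabromide, BrC(Br)(Br)Br
Why: Appel bromination of the primary allylic alcohol at low temperature, without allylic transposition or change of alkene geometry.

Step 4
Reactants: 5 prop-2-yn-1-ol
Product: 7 (2Z)-3-iodo-2-methylprop-2-en-1-ol, via alkenylmagnesium alkoxide 6 (not isolated)
Conditions: MeMgBr (2.2 equiv), CuI (10 mol %), THF, −10 °C to rt; then I2, −78 to 0 °C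
Reagents that add atoms: methylmagnesium bromide, C[Mg]Br; iodine, II
Why: Copper-catalysed anti-carbomagnesiation of the propargylic magnesium alkoxide (chelate control) followed by iodinolysis with retention gives the Z-iodide and so fixes the Z geometry of the 2-methylallylic alcohol terminus.

Step 5
Reactants: 7 (2Z)-3-iodo-2-methylprop-2-en-1-ol
Product: 8 tert-butyl{[(2Z)-3-iodo-2-methylprop-2-en-1-yl]oxy}diphenylsilane
Conditions: TBDPSCl, imidazole, CH2Cl2, 0 °C to rt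
Reagents that add atoms: tert-butyl(chloro)diphenylsilane, CC(C)(C)[Si](Cl)(c1ccccc1)c1ccccc1
Why: Silyl ether protection of the primary alcohol; the alkene geometry is not touched.

Step 6
Reactants: 8 tert-butyl{[(2Z)-3-iodo-2-methylprop-2-en-1-yl]oxy}diphenylsilane; 9 4,4,5,5-tetramethyl-2-vinyl-1,3,2-dioxaborolane
Product: 10 tert-butyl{[(2Z)-2-methylpenta-2,4-dien-1-yl]oxy}diphenylsilane
Conditions: PdCl2(dppf) (3 mol %), K2CO3, THF/H2O, 50 °C
Reagents that add atoms: none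
Why: Suzuki–Miyaura coupling of the alkenyl iodide proceeds with retention, so the new vinyl group stays cis to the CH2O group.

Step 7
Reactants: 11 2,2,6-trimethyl-4H-1,3-dioxin-4-one
Product: 12 5-iodo-2,2,6-trimethyl-4H-1,3-dioxin-4-one
Conditions: NIS, AcOH, rt, dark
Reagents that add atoms: N-iodosuccinimide, O=C1CCC(=O)N1I
Why: Electrophilic iodination at the nucleophilic α-carbon (C5) of the vinylogous ester.

Step 8
Reactants: 10 tert-butyl{[(2Z)-2-methylpenta-2,4-dien-1-yl]oxy}diphenylsilane; 12 5-iodo-2,2,6-trimethyl-4H-1,3-dioxin-4-one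
Product: 14 5-{(3Z)-5-[(tert-butyldiphenylsilyl)oxy]-4-methylpent-3-en-1-yl}-2,2,6-trimethyl-4H-1,3-dioxin-4-one, via alkyl-9-BBN adduct 13 (not isolated)
Conditions: 9-BBN, THF, 0 °C to rt; then 12, PdCl2(dppf) (5 mol %), AsPh3, Cs2CO3, DMF/H2O, rt
Reagents that add atoms: none
Why: 9-BBN hydroborates only the terminal monosubstituted alkene of the diene (anti-Markovnikov), and the homoallylic borane then undergoes B-alkyl Suzuki–Miyaura coupling with the α-iodo-enone-type iodide, leaving the Z-alkene intact.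

Step 9
Reactants: 14 5-{(3Z)-5-[(tert-butyldiphenylsilyl)oxy]-4-methylpent-3-en-1-yl}-2,2,6-trimethyl-4H-1,3-dioxin-4-one; 4 {[(2Z,6E)-8-bromo-3,7-dimethylocta-2,6-dien-1-yl]oxy}(tert-butyl)diphenylsilane
Product: 16 6-{(3E,7Z)-9-[(tert-butyldiphenylsilyl)oxy]-3,7-dimethylnona-3,7-dien-1-yl}-5-{(3Z)-5-[(tert-butyldiphenylsilyl)oxy]-4-methylpent-3-en-1-yl}-2,2-dimethyl-4H-1,3-dioxin-4-one, via lithium dienolate 15 (not isolated)
Conditions: LiN(iPr)2, THF, −78 °C; then 4, DMPU, −78 to −40 °C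
Reagents that add atoms: none
Why: γ-Alkylation of the vinylogous lithium enolate with the primary allylic bromide (SN2); the substituted C5 blocks α-attack, and the dioxinone keeps the future ketone masked.

Step 10
Reactants: 16 6-{(3E,7Z)-9-[(tert-butyldiphenylsilyl)oxy]-3,7-dimethylnona-3,7-dien-1-yl}-5-{(3Z)-5-[(tert-butyldiphenylsilyl)oxy]-4-methylpent-3-en-1-yl}-2,2-dimethyl-4H-1,3-dioxin-4-one
Product: 17 6-(2-{(2S,3S)-3-[(3Z)-5-[(tert-butyldiphenylsilyl)oxy]-3-methylpent-3-en-1-yl]-2-methyloxiran-2-yl}ethyl)-5-{(3Z)-5-[(tert-butyldiphenylsilyl)oxy]-4-methylpent-3-en-1-yl}-2,2-dimethyl-4H-1,3-dioxin-4-one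
Conditions: ent-Shi ketone (1,2:4,5-di-O-isopropylidene-β-L-erythro-2,3-hexodiulo-2,6-pyranose, 30 mol %), KHSO5 (as 2KHSO5·KHSO4·K2SO4), K2CO3, Bu4NHSO4, MeCN/CH2(OMe)2/borate buffer (pH 10.5), 0 °C
Reagents that add atoms: potassium peroxymonosulfate, [K+].[O-]S(=O)(=O)OO
Why: Shi asymmetric epoxidation through a chiral dioxirane (spiro transition state): the L-fructose-derived ketone gives the (S,S)-epoxide of the only unfunctionalised E-trisubstituted alkene, the two Z-alkenes being deactivated and shielded by their allylic silyloxy groups and the dioxinone alkene being electron-poor.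

Step 11
Reactants: 17 (2S,3S)-epoxide
Product: 18 6-{(3R,4S,7Z)-9-[(tert-butyldiphenylsilyl)oxy]-3,4-dihydroxy-3,7-dimethylnon-7-en-1-yl}-5-{(3Z)-5-[(tert-butyldiphenylsilyl)oxy]-4-methylpent-3-en-1-yl}-2,2-dimethyl-4H-1,3-dioxin-4-one
Conditions: HClO4 (5 mol %), THF/H2O (4:1), 0 °C
Reagents that add atoms: water, O
Why: Acid-catalysed epoxide hydrolysis: water opens the protonated epoxide at the tertiary carbon with inversion while the secondary C–O bond is kept, so the (2S,3S)-epoxide gives the anti (3R,4S)-diol, which carries both carbinol centres of the target.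

Step 12
Reactants: 18 (3R,4S)-diol
Product: 19 6-{(3R,4S,7Z)-9-[(tert-butyldiphenylsilyl)oxy]-3-hydroxy-3,7-dimethyl-4-[(triethylsilyl)oxy]non-7-en-1-yl}-5-{(3Z)-5-[(tert-butyldiphenylsilyl)oxy]-4-methylpent-3-en-1-yl}-2,2-dimethyl-4H-1,3-dioxin-4-one
Conditions: TESCl, imidazole, DMAP (cat.), CH2Cl2, −20 to 0 °C
Reagents that add atoms: chlorotriethylsilane, CC[Si](Cl)(CC)CC
Why: Chemoselective silylation of the secondary hydroxyl (the tertiary one is too hindered), so that only the tertiary alcohol can trap the ketene in the next step.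

Step 13
Reactants: 19 mono-TES diol
Product: 22 (7R)-7-{(1S,4Z)-6-[(tert-butyldiphenylsilyl)oxy]-1-hydroxy-4-methylhex-4-en-1-yl}-3-{(3Z)-5-[(tert-butyldiphenylsilyl)oxy]-4-methylpent-3-en-1-yl}-7-methyloxepane-2,4-dione (C3 epimers and enol), via acylketene 20 (not isolated), via silyl keto lactone 21 (not isolated)
Conditions: PhMe (2 mM), 110 °C; then HF·pyridine, pyridine, THF, 0 °C
Reagents that add atoms: none
Why: Thermal retro-hetero-Diels–Alder of the dioxinone expels acetone and the acylketene is trapped at high dilution by the only free hydroxyl (the tertiary one) in an acylketene lactonisation that forms the seven-membered β-keto lactone with both carbinol centres untouched, after which HF·pyridine removes only the triethylsilyl group.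

Step 14
Reactants: 22 seven-membered hydroxy β-keto lactone
Product: 24 (1R,5R,9S)-9-{(3Z)-5-[(tert-butyldiphenylsilyl)oxy]-3-methylpent-3-en-1-yl}-1-{(3Z)-5-[(tert-butyldiphenylsilyl)oxy]-4-methylpent-3-en-1-yl}-5-methyl-6,8-dioxabicyclo[3.2.2]nonane-2,7-dione, via α-iodo keto lactone 23 (not isolated)
Conditions: Bu4NI (20 mol %), tBuOOH (2 equiv, decane), EtOAc, 40 °C
Reagents that add atoms: none
Why: Proposed new method: a hypoiodite-catalysed transannular dehydrogenative etherification in which Bu4NI and tBuOOH generate ammonium hypoiodite that reversibly iodinates the enolisable C3 of the β-keto lactone, and the side-chain hydroxyl then displaces iodide by intramolecular SN2 at this doubly carbonyl-activated tertiary carbon, which is possible only for the C3 epimer with iodine anti to the oxygen, so both epimers funnel into one six-membered 1,4-dioxan-2-one ring and the quaternary centre (1R) is dictated by the existing tertiary centre; the closest known reactions are hypoiodite-catalysed oxidative cycloetherification of ketophenols and α-oxyacylation of 1,3-dicarbonyl compounds, not yet shown for an unactivated secondary aliphatic alcohol, a lactone-embedded 1,3-dicarbonyl or a bridged product.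

Step 15
Reactants: 24 bicyclic keto lactone
Product: 25 (1R,2S,5R,9S)-9-{(3Z)-5-[(tert-butyldiphenylsilyl)oxy]-3-methylpent-3-en-1-yl}-1-{(3Z)-5-[(tert-butyldiphenylsilyl)oxy]-4-methylpent-3-en-1-yl}-2-hydroxy-5-methyl-6,8-dioxabicyclo[3.2.2]nonan-7-one
Conditions: (R)-2-methyl-CBS-oxazaborolidine (20 mol %), catecholborane, PhMe, −78 °C
Reagents that add atoms: none
Why: Corey–Bakshi–Shibata reduction: the (R)-oxazaborolidine binds the ketone with the quaternary bridgehead as the large group and the ring CH2 as the small one and delivers hydride to give the (2S)-alcohol under reagent control, while catecholborane at −78 °C leaves the lactone and the trisubstituted alkenes alone.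

Step 16
Reactants: 25 bis-silyl ether
Product: 26 (1R,2S,5R,9S)-2-hydroxy-1-[(3Z)-5-hydroxy-4-methylpent-3-en-1-yl]-9-[(3Z)-5-hydroxy-3-methylpent-3-en-1-yl]-5-methyl-6,8-dioxabicyclo[3.2.2]nonan-7-one (CNP0105745.1)
Conditions: Bu4NF, AcOH, THF, 0 °C to rt
Reagents that add atoms: none
Why: Fluoride-mediated desilylation of both primary silyl ethers, buffered with AcOH so that the β-hydroxy lactone neither opens nor undergoes retro-aldol cleavage; no stereocentre is affected.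

**Compound list**

1 | nerol, (2Z)-3,7-dimethylocta-2,6-dien-1-ol | CC(C)=CCC/C(C)=C\CO | starting material
2 | tert-butyl{[(2Z)-3,7-dimethylocta-2,6-dien-1-yl]oxy}diphenylsilane | CC(C)=CCC/C(C)=C\CO[Si](C(C)(C)C)(c1ccccc1)c1ccccc1 | intermediate
3 | (2E,6Z)-8-[(tert-butyldiphenylsilyl)oxy]-2,6-dimethylocta-2,6-dien-1-ol | OC/C(C)=C/CC/C(C)=C\CO[Si](C(C)(C)C)(c1ccccc1)c1ccccc1 | intermediate
4 | {[(2Z,6E)-8-bromo-3,7-dimethylocta-2,6-dien-1-yl]oxy}(tert-butyl)diphenylsilane | BrC/C(C)=C/CC/C(C)=C\CO[Si](C(C)(C)C)(c1ccccc1)c1ccccc1 | intermediate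
5 | prop-2-yn-1-ol | C#CCO | starting material
6 | bromomagnesium (2Z)-3-(bromomagnesio)-2-methylprop-2-en-1-olate | Br[Mg]/C=C(/C)CO[Mg]Br | intermediate
7 | (2Z)-3-iodo-2-methylprop-2-en-1-ol | OC/C(C)=C\I | intermediate
8 | tert-butyl{[(2Z)-3-iodo-2-methylprop-2-en-1-yl]oxy}diphenylsilane | I/C=C(/C)CO[Si](C(C)(C)C)(c1ccccc1)c1ccccc1 | intermediate
9 | 4,4,5,5-tetramethyl-2-vinyl-1,3,2-dioxaborolane | C=CB1OC(C)(C)C(C)(C)O1 | starting material
10 | tert-butyl{[(2Z)-2-methylpenta-2,4-dien-1-yl]oxy}diphenylsilane | C=C/C=C(/C)CO[Si](C(C)(C)C)(c1ccccc1)c1ccccc1 | intermediate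
11 | 2,2,6-trimethyl-4H-1,3-dioxin-4-one | CC1=CC(=O)OC(C)(C)O1 | starting material
12 | 5-iodo-2,2,6-trimethyl-4H-1,3-dioxin-4-one | CC1=C(I)C(=O)OC(C)(C)O1 | intermediate
13 | 9-{(3Z)-5-[(tert-butyldiphenylsilyl)oxy]-4-methylpent-3-en-1-yl}-9-borabicyclo[3.3.1]nonane | C(C/C=C(/C)CO[Si](C(C)(C)C)(c1ccccc1)c1ccccc1)B1C2CCCC1CCC2 | intermediate
14 | 5-{(3Z)-5-[(tert-butyldiphenylsilyl)oxy]-4-methylpent-3-en-1-yl}-2,2,6-trimethyl-4H-1,3-dioxin-4-one | CC1=C(CC/C=C(/C)CO[Si](C(C)(C)C)(c2ccccc2)c2ccccc2)C(=O)OC(C)(C)O1 | intermediate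
15 | lithium 5-{(3Z)-5-[(tert-butyldiphenylsilyl)oxy]-4-methylpent-3-en-1-yl}-2,2-dimethyl-6-methylidene-6H-1,3-dioxin-4-olate | C=C1OC(C)(C)OC(O[Li])=C1CC/C=C(/C)CO[Si](C(C)(C)C)(c2ccccc2)c2ccccc2 | intermediate
16 | 6-{(3E,7Z)-9-[(tert-butyldiphenylsilyl)oxy]-3,7-dimethylnona-3,7-dien-1-yl}-5-{(3Z)-5-[(tert-butyldiphenylsilyl)oxy]-4-methylpent-3-en-1-yl}-2,2-dimethyl-4H-1,3-dioxin-4-one | O=C1OC(C)(C)OC(CC/C(C)=C/CC/C(C)=C\CO[Si](C(C)(C)C)(c2ccccc2)c2ccccc2)=C1CC/C=C(/C)CO[Si](C(C)(C)C)(c2ccccc2)c2ccccc2 | intermediate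
17 | 6-(2-{(2S,3S)-3-[(3Z)-5-[(tert-butyldiphenylsilyl)oxy]-3-methylpent-3-en-1-yl]-2-methyloxiran-2-yl}ethyl)-5-{(3Z)-5-[(tert-butyldiphenylsilyl)oxy]-4-methylpent-3-en-1-yl}-2,2-dimethyl-4H-1,3-dioxin-4-one | O=C1OC(C)(C)OC(CC[C@]2(C)O[C@H]2CC/C(C)=C\CO[Si](C(C)(C)C)(c3ccccc3)c3ccccc3)=C1CC/C=C(/C)CO[Si](C(C)(C)C)(c3ccccc3)c3ccccc3 | intermediate
18 | 6-{(3R,4S,7Z)-9-[(tert-butyldiphenylsilyl)oxy]-3,4-dihydroxy-3,7-dimethylnon-7-en-1-yl}-5-{(3Z)-5-[(tert-butyldiphenylsilyl)oxy]-4-methylpent-3-en-1-yl}-2,2-dimethyl-4H-1,3-dioxin-4-one | O=C1OC(C)(C)OC(CC[C@@](C)(O)[C@@H](O)CC/C(C)=C\CO[Si](C(C)(C)C)(c2ccccc2)c2ccccc2)=C1CC/C=C(/C)CO[Si](C(C)(C)C)(c2ccccc2)c2ccccc2 | intermediate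
19 | 6-{(3R,4S,7Z)-9-[(tert-butyldiphenylsilyl)oxy]-3-hydroxy-3,7-dimethyl-4-[(triethylsilyl)oxy]non-7-en-1-yl}-5-{(3Z)-5-[(tert-butyldiphenylsilyl)oxy]-4-methylpent-3-en-1-yl}-2,2-dimethyl-4H-1,3-dioxin-4-one | O=C1OC(C)(C)OC(CC[C@@](C)(O)[C@@H](O[Si](CC)(CC)CC)CC/C(C)=C\CO[Si](C(C)(C)C)(c2ccccc2)c2ccccc2)=C1CC/C=C(/C)CO[Si](C(C)(C)C)(c2ccccc2)c2ccccc2 | intermediate
20 | acylketene, (6R,7S,10Z)-12-[(tert-butyldiphenylsilyl)oxy]-2-{(3Z)-5-[(tert-butyldiphenylsilyl)oxy]-4-methylpent-3-en-1-yl}-6-hydroxy-6,10-dimethyl-7-[(triethylsilyl)oxy]dodeca-1,10-diene-1,3-dione | O=C=C(CC/C=C(/C)CO[Si](C(C)(C)C)(c1ccccc1)c1ccccc1)C(=O)CC[C@@](C)(O)[C@@H](O[Si](CC)(CC)CC)CC/C(C)=C\CO[Si](C(C)(C)C)(c1ccccc1)c1ccccc1 | intermediate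
21 | (7R)-7-{(1S,4Z)-6-[(tert-butyldiphenylsilyl)oxy]-4-methyl-1-[(triethylsilyl)oxy]hex-4-en-1-yl}-3-{(3Z)-5-[(tert-butyldiphenylsilyl)oxy]-4-methylpent-3-en-1-yl}-7-methyloxepane-2,4-dione (C3 epimers) | O=C1O[C@](C)(CCC(=O)C1CC/C=C(/C)CO[Si](C(C)(C)C)(c2ccccc2)c2ccccc2)[C@@H](O[Si](CC)(CC)CC)CC/C(C)=C\CO[Si](C(C)(C)C)(c2ccccc2)c2ccccc2 | intermediate
22 | (7R)-7-{(1S,4Z)-6-[(tert-butyldiphenylsilyl)oxy]-1-hydroxy-4-methylhex-4-en-1-yl}-3-{(3Z)-5-[(tert-butyldiphenylsilyl)oxy]-4-methylpent-3-en-1-yl}-7-methyloxepane-2,4-dione (C3 epimers) | O=C1O[C@](C)(CCC(=O)C1CC/C=C(/C)CO[Si](C(C)(C)C)(c2ccccc2)c2ccccc2)[C@@H](O)CC/C(C)=C\CO[Si](C(C)(C)C)(c2ccccc2)c2ccccc2 | intermediate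
23 | (7R)-3-iodo derivative of 22 (C3 epimers) | O=C1O[C@](C)(CCC(=O)C1(I)CC/C=C(/C)CO[Si](C(C)(C)C)(c2ccccc2)c2ccccc2)[C@@H](O)CC/C(C)=C\CO[Si](C(C)(C)C)(c2ccccc2)c2ccccc2 | intermediate
24 | (1R,5R,9S)-9-{(3Z)-5-[(tert-butyldiphenylsilyl)oxy]-3-methylpent-3-en-1-yl}-1-{(3Z)-5-[(tert-butyldiphenylsilyl)oxy]-4-methylpent-3-en-1-yl}-5-methyl-6,8-dioxabicyclo[3.2.2]nonane-2,7-dione | C/C(=C/CC[C@@]12O[C@@H](CC/C(C)=C\CO[Si](C(C)(C)C)(c3ccccc3)c3ccccc3)[C@@](C)(CCC1=O)OC2=O)CO[Si](C(C)(C)C)(c3ccccc3)c3ccccc3 | intermediate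
25 | (1R,2S,5R,9S)-9-{(3Z)-5-[(tert-butyldiphenylsilyl)oxy]-3-methylpent-3-en-1-yl}-1-{(3Z)-5-[(tert-butyldiphenylsilyl)oxy]-4-methylpent-3-en-1-yl}-2-hydroxy-5-methyl-6,8-dioxabicyclo[3.2.2]nonan-7-one | C/C(=C/CC[C@@]12O[C@@H](CC/C(C)=C\CO[Si](C(C)(C)C)(c3ccccc3)c3ccccc3)[C@@](C)(CC[C@@H]1O)OC2=O)CO[Si](C(C)(C)C)(c3ccccc3)c3ccccc3 | intermediate
26 | (1R,2S,5R,9S)-2-hydroxy-1-[(3Z)-5-hydroxy-4-methylpent-3-en-1-yl]-9-[(3Z)-5-hydroxy-3-methylpent-3-en-1-yl]-5-methyl-6,8-dioxabicyclo[3.2.2]nonan-7-one | C/C(=C/CC[C@@]12O[C@@H](CC/C(C)=C\CO)[C@@](C)(CC[C@@H]1O)OC2=O)CO | target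

**Step count and risks**

Total: 16 steps. Longest linear sequence: 12 steps (5 → 7 → 8 → 10 → 14 → 16 → 17 → 18 → 19 → 22 → 24 → 25 → 26, that is steps 4, 5, 6, 8, 9, 10, 11, 12, 13, 14, 15 and 16).

The three steps most likely to fail:

Step 14 (the proposed new cycloetherification). The hypoiodite may oxidise the secondary alcohol, attack an alkene, or fail to close at the hindered carbon; an acyl shift of the lactone to the neighbouring hydroxyl could also compete. The fallback uses known chemistry and sets out from 22: bromination of the β-keto lactone at C3 (NBS, NH4OAc cat., Et2O, 0 °C) gives the α-bromo keto lactone F1, and silver-assisted intramolecular substitution by the hydroxyl (AgOTf, 2,6-di-tert-butylpyridine, CH2Cl2, −20 °C to rt) closes the ether. It comes back to the route at 24.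

Step 13 (acylketene lactonisation). The tertiary alcohol is hindered and the ketene may dimerise or be quenched before the seven-membered ring closes. The fallback sets out from 19: the acylketene is intercepted with tert-butanethiol (10 equiv, PhMe, 110 °C) to give the S-tert-butyl β-keto thioester F2, which is lactonised at room temperature by thiophile activation (AgOCOCF3, THF, 2 mM) to 21, and HF·pyridine then frees the secondary alcohol. It comes back to the route at 22.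

Step 10 (Shi epoxidation). The two Z-allylic silyl ether alkenes may compete with the central alkene, and the less common enantiomer of the ketone is needed. The fallback sets out from 3 and places the epoxide before the fragment union: Sharpless asymmetric epoxidation (Ti(OiPr)4, L-(+)-diethyl tartrate, tBuOOH, 4 Å sieves, CH2Cl2, −20 °C), directed by the allylic hydroxyl, gives the epoxy alcohol F3; Tf2O and 2,6-lutidine (CH2Cl2, −78 °C) give the epoxy triflate F4; alkylation of F4 with lithium dienolate 15 (THF/DMPU, −78 °C) gives the epoxide. It comes back to the route at 17 and replaces steps 3, 9 and 10.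

Further compounds
F1 | step 14 | (7R)-3-bromo-7-{(1S,4Z)-6-[(tert-butyldiphenylsilyl)oxy]-1-hydroxy-4-methylhex-4-en-1-yl}-3-{(3Z)-5-[(tert-butyldiphenylsilyl)oxy]-4-methylpent-3-en-1-yl}-7-methyloxepane-2,4-dione | O=C1O[C@](C)(CCC(=O)C1(Br)CC/C=C(/C)CO[Si](C(C)(C)C)(c2ccccc2)c2ccccc2)[C@@H](O)CC/C(C)=C\CO[Si](C(C)(C)C)(c2ccccc2)c2ccccc2
F2 | step 13 | S-tert-butyl (6R,7S,10Z)-12-[(tert-butyldiphenylsilyl)oxy]-2-{(3Z)-5-[(tert-butyldiphenylsilyl)oxy]-4-methylpent-3-en-1-yl}-6-hydroxy-6,10-dimethyl-3-oxo-7-[(triethylsilyl)oxy]dodec-10-enethioate | CC(C)(C)SC(=O)C(CC/C=C(/C)CO[Si](C(C)(C)C)(c1ccccc1)c1ccccc1)C(=O)CC[C@@](C)(O)[C@@H](O[Si](CC)(CC)CC)CC/C(C)=C\CO[Si](C(C)(C)C)(c1ccccc1)c1ccccc1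
F3 | step 10 | {(2S,3S)-3-[(3Z)-5-[(tert-butyldiphenylsilyl)oxy]-3-methylpent-3-en-1-yl]-2-methyloxiran-2-yl}methanol | OC[C@]1(C)O[C@H]1CC/C(C)=C\CO[Si](C(C)(C)C)(c2ccccc2)c2ccccc2
F4 | step 10 | {(2S,3S)-3-[(3Z)-5-[(tert-butyldiphenylsilyl)oxy]-3-methylpent-3-en-1-yl]-2-methyloxiran-2-yl}methyl trifluoromethanesulfonate | FC(F)(F)S(=O)(=O)OC[C@]1(C)O[C@H]1CC/C(C)=C\CO[Si](C(C)(C)C)(c2ccccc2)c2ccccc2
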